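The target is a 19-membered macrocycle of four arenes: ring A (4-hydroxy-3-aryloxyphenyl), ring B (meta-phenylene), ring C (the catechol ring) and ring D (para-phenylene). Everything rests on disconnecting the CH2–CH2 bridge between ring D and ring A. Both bridge carbons are benzylic and each sits para to an oxygen, so both can be formyl carbons brought in unchanged with 4-fluorobenzaldehyde and isovanillin. An intramolecular McMurry coupling of the open-chain dialdehyde (ring A–O–ring B–CH=CH–ring C–O–ring D) closes the macrocycle at that bond as a stilbene in one operation; a single hydrogenation then saturates both two-carbon bridges and BBr3 frees the three phenols.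

Key step: step 4

Remark: the target has no stereocentre; the alkene geometries created on the way are removed by the hydrogenation, so no stereocontrol is required.

Step 1
Reactants: 1 3-hydroxy-4,5-dimethoxybenzaldehyde; 2 diethyl (3-bromobenzyl)phosphonate
Product: 3 5-[(E)-2-(3-bromophenyl)ethenyl]-2,3-dimethoxyphenol
Conditions: KOtBu (2.5 equiv), DMF, 0 °C to rt; then aq. HCl
Reagents that add atoms: none
Why: Horner–Wadsworth–Emmons olefination; the phenoxide of 1 is meta to the formyl group and does not deactivate it by resonance, the benzylic phosphonate anion should give the E-stilbene, and the aryl bromide is inert.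

Step 2
Reactants: 3 5-[(E)-2-(3-bromophenyl)ethenyl]-2,3-dimethoxyphenol; 4 4-fluorobenzaldehyde
Product: 5 4-{5-[(E)-2-(3-bromophenyl)ethenyl]-2,3-dimethoxyphenoxy}benzaldehyde
Conditions: K2CO3, DMF, 120 °C
Reagents that add atoms: none
Why: Nucleophilic aromatic substitution (SNAr); the para-formyl group activates fluoride displacement by the phenoxide of 3, while the unactivated aryl bromide on ring B should stay untouched without a metal catalyst.

Step 3
Reactants: 5 4-{5-[(E)-2-(3-bromophenyl)ethenyl]-2,3-dimethoxyphenoxy}benzaldehyde; 6 isovanillin (3-hydroxy-4-methoxybenzaldehyde)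
Product: 7 3-(3-{(E)-2-[3-(4-formylphenoxy)-4,5-dimethoxyphenyl]ethenyl}phenoxy)-4-methoxybenzaldehyde
Conditions: CuI (20 mol%), N,N-dimethylglycine hydrochloride, Cs2CO3, 1,4-dioxane, 100 °C
Reagents that add atoms: none
Why: Ullmann-type diaryl ether synthesis catalysed by monovalent copper; the caesium phenoxide of 6 should couple at the only C–Br bond, on ring B, and both aldehydes and the stilbene tolerate the carbonate base in dioxane.

Step 4
Reactants: 7 3-(3-{(E)-2-[3-(4-formylphenoxy)-4,5-dimethoxyphenyl]ethenyl}phenoxy)-4-methoxybenzaldehyde
Product: 9 macrocyclic bis-stilbene (19-membered ring; CH=CH between rings B and C kept E; new CH=CH between rings D and A drawn Z; three OMe groups), via macrocyclic titanium pinacolate 8 (not isolated)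
Conditions: TiCl4 (10 equiv), Zn dust (20 equiv), pyridine, THF, reflux; 7 added by syringe pump over 24 h to about 2 mM final concentration
Reagents that add atoms: none
Why: McMurry reductive carbonyl coupling: low-valent titanium made from TiCl4 and Zn reduces both formyl groups to ketyl radicals, these join to the titanium pinacolate 8, and at reflux the pinacolate is deoxygenated to the C=C bond between the former formyl carbon on ring D and that on ring A. The closest known reaction type is the McMurry macrocyclisation of aromatic dialdehydes to macrocyclic stilbenes and stilbenophanes. The single ring closed is the 19-membered macrocycle, closed by end-to-end coupling of the two terminal carbonyl carbons of one chain; no stereocentre is set, and the geometry of the new alkene (Z expected, because a simple geometric estimate puts the two ether oxygens held by the rigid E-configured ring B–ring C stilbene about 9 Å apart, a span that a Z-stilbene between rings D and A fits) is erased in step 5. The selectivity needed is ring closure over intermolecular coupling; slow addition into excess reagent keeps the concentration of free dialdehyde minimal, and the two diaryl ether hinges allow the chain to fold so that both aldehydes reach the same titanium surface. The two aldehydes need not be differentiated, since the only intramolecular coupling possible forms the desired bond, and aryl methyl ethers, diaryl ethers and the existing stilbene are inert to the reagent.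

Step 5
Reactants: 9 macrocyclic bis-stilbene
Product: 10 tri-O-methyl ether of the target (both bridges CH2CH2; OMe on ring A para to the bridge; two OMe on ring C)
Conditions: H2 (1 atm), 10% Pd/C, EtOAc/MeOH, rt
Reagents that add atoms: none
Why: Heterogeneous catalytic hydrogenation should saturate both stilbene C=C bonds, either geometry of the ring-closing alkene converging on the same CH2–CH2 bridge, while aryl methyl ethers and diaryl ethers are not hydrogenolysed under these mild conditions.

Step 6
Reactants: 10 tri-O-methyl ether of the target
Product: 11 target (CNP0495401.0; the triphenol macrocycle)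
Conditions: BBr3 (9 equiv), CH2Cl2, −78 °C to rt; then H2O
Reagents that add atoms: none
Why: Lewis-acid cleavage of aryl methyl ethers: bromide attacks the methyl carbon of each boron-complexed ArOMe, whereas the diaryl ethers offer no sp3 carbon and should survive; aqueous work-up frees the three phenols.

Compound list
1 | 3-hydroxy-4,5-dimethoxybenzaldehyde | COc1cc(C=O)cc(O)c1OC | starting material
2 | diethyl (3-bromobenzyl)phosphonate | CCOP(=O)(Cc1cccc(Br)c1)OCC | starting material
3 | 5-[(E)-2-(3-bromophenyl)ethenyl]-2,3-dimethoxyphenol | COc1cc(/C=C/c2cccc(Br)c2)cc(O)c1OC | intermediate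
4 | 4-fluorobenzaldehyde | O=Cc1ccc(F)cc1 | starting material
5 | 4-{5-[(E)-2-(3-bromophenyl)ethenyl]-2,3-dimethoxyphenoxy}benzaldehyde | COc1cc(/C=C/c2cccc(Br)c2)cc(Oc2ccc(C=O)cc2)c1OC | intermediate
6 | isovanillin (3-hydroxy-4-methoxybenzaldehyde) | COc1ccc(C=O)cc1O | starting material
7 | 3-(3-{(E)-2-[3-(4-formylphenoxy)-4,5-dimethoxyphenyl]ethenyl}phenoxy)-4-methoxybenzaldehyde | COc1ccc(C=O)cc1Oc1cccc(/C=C/c2cc(OC)c(OC)c(Oc3ccc(C=O)cc3)c2)c1 | intermediate
8 | macrocyclic pinacol between the ring D and ring A benzylic carbons, present as its titanium diolate (SMILES of the parent 1,2-diol; configuration of the two carbinol carbons uncontrolled and lost on deoxygenation) | O1c2cccc(c2)/C=C/c2cc(OC)c(OC)c(c2)Oc2ccc(cc2)C(O)C(O)c2ccc(OC)c1c2 | intermediate (not isolated)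
9 | macrocyclic bis-stilbene (E between rings B and C; Z drawn between rings D and A; three OMe) | O1c2cccc(c2)/C=C/c2cc(OC)c(OC)c(c2)Oc2ccc(cc2)/C=C\c2ccc(OC)c1c2 | intermediate
10 | tri-O-methyl ether of the target (saturated macrocycle) | COc1ccc2cc1Oc1cccc(c1)CCc1cc(OC)c(OC)c(c1)Oc1ccc(cc1)CC2 | intermediate
11 | target CNP0495401.0 | Oc1ccc2cc1Oc1cccc(c1)CCc1cc(O)c(O)c(c1)Oc1ccc(cc1)CC2 | target

Total step count: 6
Longest linear sequence: 6 steps (1 to 11)

Steps most likely to fail

Step 4 (macrocyclisation). The rigid E-stilbene between rings B and C may hold the two formyl groups apart, so that intermolecular coupling to oligomers outruns ring closure or the reaction stalls at the pinacol stage.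

Step 3 (diaryl ether on ring B). Coupling of the ortho-methoxy phenoxide may be slow, leaving time for hydrodebromination of 5, for aryloxide exchange at the formyl-activated diaryl ether, or for base-induced decay of the aldehydes. The fallback sets out from 5 and reverses the polarity. Miyaura borylation (B2pin2, Pd(dppf)Cl2, KOAc, dioxane, 80 °C) gives the pinacol boronate 4-{2,3-dimethoxy-5-[(E)-2-[3-(4,4,5,5-tetramethyl-1,3,2-dioxaborolan-2-yl)phenyl]ethenyl]phenoxy}benzaldehyde F1. Oxidative Chan–Lam coupling of F1 with 6 (Cu(OAc)2, B(OH)3, Et3N, 4 Å MS, MeCN, air, 80 °C) then forms the same C–O bond under weakly basic conditions and comes back at 7.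

Step 1 (olefination of a free phenol). The potassium phenoxide of 1 may precipitate or react sluggishly, giving incomplete olefination. The fallback sets out from 1 and masks the phenol first, with a nitrile as latent formyl group so that only one aldehyde is present. SNAr of 1 with 4-fluorobenzonitrile (K2CO3, DMF, 120 °C) gives 4-(5-formyl-2,3-dimethoxyphenoxy)benzonitrile F2. Horner–Wadsworth–Emmons reaction with 2 (KOtBu, THF, 0 °C) gives 4-{5-[(E)-2-(3-bromophenyl)ethenyl]-2,3-dimethoxyphenoxy}benzonitrile F3. Reduction of the nitrile with i-Bu2AlH (toluene, −78 °C; then aq. HCl) comes back at 5.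

Further compounds
F1 | step 3 | 4-{2,3-dimethoxy-5-[(E)-2-[3-(4,4,5,5-tetramethyl-1,3,2-dioxaborolan-2-yl)phenyl]ethenyl]phenoxy}benzaldehyde | COc1cc(/C=C/c2cccc(B3OC(C)(C)C(C)(C)O3)c2)cc(Oc2ccc(C=O)cc2)c1OC
F2 | step 1 | 4-(5-formyl-2,3-dimethoxyphenoxy)benzonitrile | COc1cc(C=O)cc(Oc2ccc(C#N)cc2)c1OC
F3 | step 1 | 4-{5-[(E)-2-(3-bromophenyl)ethenyl]-2,3-dimethoxyphenoxy}benzonitrile | COc1cc(/C=C/c2cccc(Br)c2)cc(Oc2ccc(C#N)cc2)c1OC
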